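**Retrosynthetic overview**
1. Target 14 ⇒ 17,19-diol 11: the C18–O bond is made last, by 19-O-silyl-directed C–H silylation/oxidation of the C4 methyl (key step, new substrate class).
2. 11 ⇒ andrograpanin 7: the C17–O bond comes from the 8,17-epoxide, a hydride shift to the aldehyde, equilibration of C8 and reduction.
3. 7 ⇒ andrographolide 1: the C14–O bond is removed by reductive allylic transposition (this gives the butenolide) and the C3–O bond by radical opening of a 3,19-thionocarbonate.
4. Rings: none is built. Rings A and B (trans-decalin with C5, C9, C10) and the lactone ring come intact from 1; only temporary heterocycles are made and opened, in the order thionocarbonate, epoxide, oxasilolane.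

Assumption: andrographolide, the bulk ent-labdane from Andrographis paniculata with the target's absolute configuration at C5, C9 and C10, is taken as a cheap commercial starting material; labdane numbering (C1–C20) is used throughout.

**Step 1**
Reactants: 1 andrographolide
Product: 2 3,19-O-thiocarbonylandrographolide
Conditions: 1,1'-thiocarbonyldiimidazole (1.1 equiv, slow addition), DMAP (0.1 equiv), THF, 0 °C to 23 °C
Reagents that add atoms: 1,1'-thiocarbonyldiimidazole, S=C(n1ccnc1)n1ccnc1
Why: Thiocarbonyl transfer (O-acylation): the primary 19-OH reacts first and the neighbouring 3-OH then closes the six-membered cyclic thionocarbonate intramolecularly, faster than the lone 14-OH is acylated, and no stereocentre is touched.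

**Step 2**
Reactants: 2 3,19-O-thiocarbonylandrographolide
Product: 5 14-deoxy-3,19-O-thiocarbonylandrographolide, via C14 sulfonylhydrazine adduct 3 (not isolated), via C14 allylic diazene 4 (not isolated)
Conditions: PPh3, DEAD, 2-nitrobenzenesulfonylhydrazide, N-methylmorpholine, −30 °C, then 23 °C
Reagents that add atoms: none
Why: Myers reductive allylic transposition: Mitsunobu displacement of the allylic 14-OH, loss of the sulfinic acid and retro-ene loss of N2 from the diazene put hydrogen on C12 and move the alkene to C13=C14 (the conjugated butenolide), which removes the C14 stereocentre and creates no new one.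

**Step 3**
Reactants: 5 14-deoxy-3,19-O-thiocarbonylandrographolide
Product: 7 andrograpanin (3,14-dideoxyandrographolide), via S-stannyl thiocarbonate 6 (not isolated)
Conditions: Bu3SnH, AIBN (cat.), PhMe, 100 °C; then KF, MeOH/H2O, 23 °C
Reagents that add atoms: none
Why: Barton–McCombie deoxygenation of a cyclic thionocarbonate: the stannyl radical adds to C=S and β-scission breaks the C3–O bond (secondary radical) rather than the neopentyl C19–O bond, so C3 becomes CH2 and fluoride hydrolysis of the stannyl thiocarbonate left on O19 returns the 19-OH.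

**Step 4**
Reactants: 7 andrograpanin
Product: 8 8,17-epoxyandrograpanin
Conditions: mCPBA (1.2 equiv), CH2Cl2, 0 °C
Reagents that add atoms: mCPBA, OOC(=O)c1cccc(Cl)c1
Why: Prilezhaev epoxidation: only the electron-rich exocyclic 1,1-disubstituted alkene reacts (the butenolide alkene is electron-poor), mainly from the face anti to the axial C10 methyl, and the C8 configuration formed here is reset in step 5.

**Step 5**
Reactants: 8 8,17-epoxyandrograpanin
Product: 11 17,19-diol (C8 CH2OH equatorial), via axial C17 aldehyde 9 (not isolated), via equatorial C17 aldehyde 10 (not isolated)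
Conditions: BF3·OEt2 (0.2 equiv), CH2Cl2, −78 to −20 °C; then K2CO3 (0.5 equiv), MeOH, 23 °C; then NaBH4, −20 °C
Reagents that add atoms: none
Why: Meinwald rearrangement (opening to the tertiary C8 cation, 1,2-hydride shift from C17) gives the aldehyde, carbonate enolisation equilibrates C8 to the equatorial CHO (trans to the C9 chain, free of the 1,3-diaxial clash with the C10 methyl), and NaBH4 1,2-reduction fixes this configuration without touching the butenolide at low temperature.

**Step 6**
Reactants: 11 17,19-diol
Product: 14 target triol CNP0271381.1, via bis-silyl ether 12 (not isolated), via spiro oxasilolane 13 (not isolated)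
Conditions: Et2SiH2 (4 equiv), [Ir(cod)OMe]2 (0.5 mol%), THF, 23 °C, then evaporate; [Ir(cod)OMe]2 (2 mol%), 3,4,7,8-Me4phen (5 mol%), norbornene (1.5 equiv), THF, 100 °C; then 30% H2O2, KHCO3, KF, THF/MeOH, 40 °C
Reagents that add atoms: hydrogen peroxide, OO
Why: Proposed new method: iridium-catalysed γ-C(sp3)–H silylation directed by the (hydrido)silyl ether of a primary neopentyl alcohol, run beside a butenolide; the Si–H of the 19-O-SiEt2H group adds to the iridium phenanthroline silyl complex, the C18 methyl C–H (the only primary γ-C–H, held close by the quaternary C4) is cleaved through a six-membered iridacycle, C–Si reductive elimination closes the oxasilolane while norbornene takes up H2, and Tamao–Fleming oxidation then turns C18–Si into the C18–O bond and frees both silyl ethers (the 17-O-silyl group has no primary γ-C–H and is only a temporary mask); the closest known reaction type is the alcohol-directed iridium-catalysed C–H silylation/oxidation to 1,3-diols, established to my knowledge for silyl ethers of secondary and tertiary alcohols; C4 becomes non-stereogenic and no other centre is touched.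

**Compound list**
1 | andrographolide, (3E,4S)-3-{2-[(1R,4aS,5R,6R,8aS)-6-hydroxy-5-(hydroxymethyl)-5,8a-dimethyl-2-methylidenedecahydronaphthalen-1-yl]ethylidene}-4-hydroxyoxolan-2-one | C[C@@]12CC[C@@H](O)[C@@](C)(CO)[C@H]1CCC(=C)[C@H]2C/C=C3/C(=O)OC[C@H]3O | starting material
2 | 3,19-O-thiocarbonylandrographolide (six-membered cyclic thionocarbonate across O3 and O19, 14-OH free) | C[C@@]12CC[C@H]3OC(=S)OC[C@@]3(C)[C@H]1CCC(=C)[C@H]2C/C=C4/C(=O)OC[C@H]4O | intermediate
3 | C14 N-(2-nitrophenylsulfonyl)hydrazine adduct of 2 (C14 inverted) | C[C@@]12CC[C@H]3OC(=S)OC[C@@]3(C)[C@H]1CCC(=C)[C@H]2C/C=C4/C(=O)OC[C@@H]4N(N)S(=O)(=O)c5ccccc5[N+](=O)[O-] | intermediate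
4 | C14 allylic monoalkyl diazene | C[C@@]12CC[C@H]3OC(=S)OC[C@@]3(C)[C@H]1CCC(=C)[C@H]2C/C=C4/C(=O)OC[C@@H]4N=N | intermediate
5 | 14-deoxy-3,19-O-thiocarbonylandrographolide (C12 CH2, C13=C14 butenolide) | C[C@@]12CC[C@H]3OC(=S)OC[C@@]3(C)[C@H]1CCC(=C)[C@H]2CCC4=CCOC4=O | intermediate
6 | andrograpanin 19-O-[(tributylstannylthio)carbonyl] derivative | C[C@@]12CCC[C@@](C)(COC(=O)S[Sn](CCCC)(CCCC)CCCC)[C@H]1CCC(=C)[C@H]2CCC3=CCOC3=O | intermediate
7 | andrograpanin (19-hydroxy-ent-labda-8(17),13-dien-16,15-olide) | C[C@@]12CCC[C@@](C)(CO)[C@H]1CCC(=C)[C@H]2CCC3=CCOC3=O | intermediate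
8 | 8,17-epoxyandrograpanin (major epimer, oxygen anti to the C10 methyl) | C[C@@]12CCC[C@@](C)(CO)[C@H]1CC[C@@]3(CO3)[C@H]2CCC4=CCOC4=O | intermediate
9 | 19-hydroxy C17 aldehyde, 8-epimer (CHO axial, cis to the C10 methyl) | C[C@@]12CCC[C@@](C)(CO)[C@H]1CC[C@@H](C=O)[C@H]2CCC3=CCOC3=O | intermediate
10 | 19-hydroxy C17 aldehyde (CHO equatorial, trans to the C9 chain and the C10 methyl) | C[C@@]12CCC[C@@](C)(CO)[C@H]1CC[C@H](C=O)[C@H]2CCC3=CCOC3=O | intermediate
11 | 17,19-dihydroxy-ent-labd-13-en-16,15-olide (C8 CH2OH equatorial) | C[C@@]12CCC[C@@](C)(CO)[C@H]1CC[C@H](CO)[C@H]2CCC3=CCOC3=O | intermediate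
12 | 17,19-bis-O-(diethylsilyl) ether of 11 | C[C@@]12CCC[C@@](C)(CO[SiH](CC)CC)[C@H]1CC[C@H](CO[SiH](CC)CC)[C@H]2CCC3=CCOC3=O | intermediate
13 | spiro 2,2-diethyl-1-oxa-2-silacyclopentane at C4 (ring O19–Si–C18–C4–C19), 17-O-diethylsilyl ether | C[C@@]12CCC[C@@]3(CO[Si](CC)(CC)C3)[C@H]1CC[C@H](CO[SiH](CC)CC)[C@H]2CCC4=CCOC4=O | intermediate
14 | CNP0271381.1, 17,18,19-trihydroxy-ent-labd-13-en-16,15-olide (C8 CH2OH equatorial) | C[C@@]12CCCC(CO)(CO)[C@H]1CC[C@H](CO)[C@H]2CCC3=CCOC3=O | target

**Totals**
Total steps: 6. Longest linear sequence: 6 (fully linear from 1).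

**Three steps most likely to fail**

Step 6 (the proposed new step). The likely failures are dialkoxysilane formation from the primary alcohols, reduction or hydrosilylation of the butenolide by iridium hydride species, and slow cyclometalation. The fallback uses known carboxylate-directed palladium chemistry; it sets out from 11 and comes back at 14. Oxidise both primary alcohols (TEMPO, PhI(OAc)2, MeCN/H2O; then NaClO2) to the 17,19-dioic acid F5. Subject it to β-C(sp3)–H lactonisation of the α-quaternary acid (divalent palladium catalyst Pd(CH3CN)2Cl2, mono-N-protected β-amino acid ligand, TBHP, CsHCO3, HFIP, 60 °C), which forms the C18–O bond as the C19/C18 β-lactone 17-acid F6. Open the β-lactone (LiOH, THF/H2O; acidify to re-close the butenolide) to the 18-hydroxy-17,19-dioic acid F7. Reduce both carboxylic acids with BH3·THF at 0 °C, which is faster than attack on the butenolide, to reach 14.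

Step 2. The hydrazide may attack C12 (SN2′), which would give the exocyclic alkene isomer, or the activated alcohol may eliminate to the 11,12-diene. The fallback replaces the Mitsunobu/diazene path by a polar addition–elimination; it sets out from 2 and comes back at 5. Acetylate the 14-OH (Ac2O, DMAP, CH2Cl2, 0 °C) to 14-O-acetyl-3,19-O-thiocarbonylandrographolide F1. Treat F1 with NaBH4 (THF/MeOH, −30 °C): conjugate hydride addition at C12 and E1cB loss of the C14 acetate give 5.

Step 5. The C8 cation may lose a proton to give allylic alcohols, and the base step may harm the butenolide. The fallback avoids the epoxide; it sets out from 7, bypasses 8 and comes back at 11. Hydroborate with 9-BBN (THF, 23–50 °C; NaBO3·4H2O), which attacks anti to the C10 methyl and gives the 8-epi-17,19-diol F2. Oxidise with Dess–Martin periodinane (NaHCO3, CH2Cl2) to the 8-epi-17,19-dial F3. Equilibrate C8 (K2CO3, MeOH, 23 °C) to the 17,19-dial F4 with the C8 formyl group equatorial. Reduce both aldehydes with NaBH4 (MeOH, −20 °C) to 11.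

**Further compounds**
F1 | step 2 | 14-O-acetyl-3,19-O-thiocarbonylandrographolide | C[C@@]12CC[C@H]3OC(=S)OC[C@@]3(C)[C@H]1CCC(=C)[C@H]2C/C=C4/C(=O)OC[C@H]4OC(C)=O
F2 | step 5 | 8-epi-17,19-diol (C8 CH2OH axial) | C[C@@]12CCC[C@@](C)(CO)[C@H]1CC[C@@H](CO)[C@H]2CCC3=CCOC3=O
F3 | step 5 | 8-epi-17,19-dial | C[C@@]12CCC[C@@](C)(C=O)[C@H]1CC[C@@H](C=O)[C@H]2CCC3=CCOC3=O
F4 | step 5 | 17,19-dial (C8 CHO equatorial) | C[C@@]12CCC[C@@](C)(C=O)[C@H]1CC[C@H](C=O)[C@H]2CCC3=CCOC3=O
F5 | step 6 | 17,19-dioic acid | C[C@@]12CCC[C@@](C)(C(=O)O)[C@H]1CC[C@H](C(=O)O)[C@H]2CCC3=CCOC3=O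
F6 | step 6 | C19/C18 spiro β-lactone 17-acid | C[C@@]12CCC[C@]3(COC3=O)[C@H]1CC[C@H](C(=O)O)[C@H]2CCC4=CCOC4=O
F7 | step 6 | 18-hydroxy-17,19-dioic acid | C[C@@]12CCC[C@@](CO)(C(=O)O)[C@H]1CC[C@H](C(=O)O)[C@H]2CCC3=CCOC3=O
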